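## Retrosynthetic overview

1. The butanolide is made last: a catalytic asymmetric Baeyer–Villiger desymmetrisation of a spiro-cyclobutanone sets C13.
2. Key disconnection is the C9–O9 spiro-ether bond. It forms when the tetrasubstituted C8=C9 alkene is oxidised at an anode to its radical cation and trapped by the side-chain tertiary alcohol; the C8 radical is oxidised on and captured by the 7β-acetate, which ends as the 8β-acetate.
3. The side chain comes from acetylide addition of a cyclobutanol alkyne to the C9 ketone, then oxidative allylic transposition to the 7-oxo-Δ8 enone.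
4. The decalin comes from an enantioselective Diels–Alder reaction of 2,6-dimethylbenzoquinone with methyl pentadienoate; C4 and C5 are reset by dienediolate methylation, and C6 reduction closes the 19,6-lactone.
5. Ring order: ring B (quinone) → ring A (Diels–Alder) → γ-lactone → spiro-tetrahydrofuran (radical cation) → butanolide (Baeyer–Villiger).

Assumption: carbons keep the labdane numbers of the target throughout (C17, C18, C20 = methyls on C8, C4, C10; C19 = carboxyl carbon on C4; C11–C16 = side chain; β = face of the C10 methyl), and the silyl group of starting material 10 is a protecting group.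

## Route

Step 1
Reactants: 1 2-methylphenol (o-cresol)
Product: 2 2,6-dimethylphenol
Conditions: MeOH, MgO, 450 °C, vapour phase (flow)
Reagents that add atoms: methanol, CO
Why: Heterogeneous ortho-selective C-methylation of a phenol with methanol over MgO (the 2,6-xylenol process) alkylates the only free ortho position; no stereocentre is formed.

Step 2
Reactants: 2 2,6-dimethylphenol
Product: 3 2,6-dimethyl-1,4-benzoquinone
Conditions: O2 (1 atm), Co(salen) (C16H14CoN2O2, 5 mol %), DMF, rt
Reagents that add atoms: dioxygen, O=O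
Why: Co(salen)-catalysed aerobic para-oxidation of a 2,6-disubstituted phenol gives the p-quinone cleanly because both ortho positions are blocked.

Step 3
Reactants: 3 2,6-dimethyl-1,4-benzoquinone; 4 methyl (2E)-penta-2,4-dienoate
Product: 5 endo cis-fused adduct methyl 4a,6-dimethyl-5,8-dioxo-1,4,4a,5,8,8a-hexahydronaphthalene-1-carboxylate (10β-Me; 5β-H; 4α-CO2Me)
Conditions: (R)-2-(o-tolyl)oxazaborolidine from (R)-diphenylprolinol (20 mol %), HNTf2 (18 mol %), CH2Cl2, −40 → −20 °C
Reagents that add atoms: none
Why: Enantioselective quinone Diels–Alder reaction with a Corey oxazaborolidinium catalyst: the Lewis acid binds the unhindered C6 carbonyl (α-C–H contact at C5), so the CH2 terminus of the diene bonds to the methyl-bearing carbon C10 and the ester terminus to C5 through an endo transition state, fixing C10 as S (the antipodal catalyst would give the mirror image); the C4 and C5 centres formed here are reset in step 4.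

Step 4
Reactants: 5 endo cis-fused Diels–Alder adduct
Product: 7 trans-fused keto ester methyl 1,4a,6-trimethyl-5,8-dioxo-1,4,4a,5,8,8a-hexahydronaphthalene-1-carboxylate (4α-Me; 4β-CO2Me; 5α-H; 10β-Me), via dilithium dienediolate 6 (not isolated)
Conditions: LDA (2.3 equiv), THF–DMPU, −78 → −30 °C; MeI (1.1 equiv), −78 °C; AcOH
Reagents that add atoms: iodomethane, CI
Why: Double deprotonation of the γ-keto ester gives dienediolate 6 with C4 and C5 both planar; enolate C-alkylation occurs at the more nucleophilic, less hindered ester α-carbon C4 from the face anti to the C10 methyl (C18 α, C19 β), and protonation of the remaining C5 enolate gives the trans ring fusion (5α-H), the stable arrangement with quaternary C4 and C10.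

Step 5
Reactants: 7 trans-fused keto ester
Product: 9 lactone enone 6β-hydroxy-4α,8,10β-trimethyl-9-oxo-Δ2,Δ7-octalin-4β-carboxylic acid 19,6β-lactone (5α-H), via 6β-hydroxy ester 8 (not isolated)
Conditions: NaBH4, CeCl3·7H2O, MeOH, −78 → 0 °C; then TsOH·H2O (cat.), PhMe, 40 °C
Reagents that add atoms: none
Why: Luche 1,2-reduction attacks the less hindered C6 carbonyl from the α face (the β face is blocked by the C10 methyl and the axial 4β-ester) to give 6β-alcohol 8, whose 1,3-diaxial relation to C19 drives lactonisation.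

Step 6
Reactants: 10 3-[(tert-butyldimethylsilyl)oxy]cyclobutan-1-one
Product: 11 cis-3-[(tert-butyldimethylsilyl)oxy]-1-ethynylcyclobutan-1-ol (OH cis to OSi)
Conditions: HC≡CMgBr, THF, −78 → 0 °C; H2O
Reagents that add atoms: ethynylmagnesium bromide, C#C[Mg]Br
Why: Grignard 1,2-addition anti to the 3-silyloxy group; the cis/trans relation is without consequence because the silyloxy carbon later becomes the ketone, and 11 is achiral.

Step 7
Reactants: 9 lactone enone; 11 cis-3-[(tert-butyldimethylsilyl)oxy]-1-ethynylcyclobutan-1-ol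
Product: 13 9β-hydroxy-9α-alkynyl adduct (tertiary allylic and propargylic alcohol; Δ2 and Δ7 retained), via dilithio alkynide 12 (not isolated)
Conditions: 11 (1.5 equiv), n-BuLi (3.0 equiv), THF, −78 °C; then 9, −78 → −20 °C; H2O
Reagents that add atoms: none
Why: Acetylide 1,2-addition of 12 to the hindered enone carbonyl, expected from the α face anti to the C10 methyl; the new C9 carbinol centre is removed in step 8, and the neopentyl lactone is not attacked.

Step 8
Reactants: 13 9β-hydroxy-9α-alkynyl adduct
Product: 14 enynone (7-oxo; C8=C9 tetrasubstituted and conjugated to C11≡C12; Δ2 retained)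
Conditions: IBX (2.5 equiv), DMSO, 55 °C
Reagents that add atoms: none
Why: IBX-mediated oxidative 1,3-transposition of a tertiary allylic alcohol (Dauben–Babler type) moves the oxygen to C7 and the double bond into the C8=C9 position; the non-allylic tertiary cyclobutanol and the silyl ether are inert.

Step 9
Reactants: 14 enynone
Product: 15 saturated-side-chain enone (7-oxo-Δ8; ring A saturated; C11–C12 saturated)
Conditions: H2 (1 atm), Pd/C (10 wt % palladium on carbon), EtOAc, rt
Reagents that add atoms: none
Why: Heterogeneous hydrogenation saturates the alkyne and the disubstituted C2=C3 alkene while the tetrasubstituted conjugated C8=C9 alkene and the silyl ether survive.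

Step 10
Reactants: 15 saturated-side-chain enone
Product: 16 7β-allylic alcohol (Δ8)
Conditions: NaBH4, CeCl3·7H2O, MeOH, −78 °C
Reagents that add atoms: none
Why: Luche 1,2-reduction with hydride entering from the α face (the β face is screened by the 6β-lactone oxygen and the C10 methyl) gives the pseudo-equatorial 7β-alcohol; the lactone is untouched.

Step 11
Reactants: 16 7β-allylic alcohol
Product: 17 7β-allylic acetate (Δ8; free tertiary cyclobutanol)
Conditions: Ac2O, pyridine, CH2Cl2, 0 °C → rt
Reagents that add atoms: acetic anhydride, CC(=O)OC(C)=O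
Why: Acetylation of the secondary alcohol; the tertiary cyclobutanol is not acylated without a nucleophilic catalyst.

Step 12
Reactants: 17 7β-allylic acetate
Product: 21 8β-acetoxy-7β-hydroxy-9α,13-epoxy spiro ether (spiro-cyclobutane still carrying OTBS; 8α-Me), via alkene radical cation 18 (not isolated), via tertiary C8 radical 19 (not isolated), via dioxolanylium cation 20 (not isolated)
Conditions: reticulated vitreous carbon anode, Pt cathode, undivided cell, constant current (2.2 F/mol), LiClO4 (0.1 M), 2,6-lutidine, MeCN, rt; then H2O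
Reagents that add atoms: water, O
Why: Proposed new method: anodic one-electron oxidation of the electron-rich tetrasubstituted C8=C9 alkene gives radical cation 18, which the tethered tertiary alcohol traps 5-exo at C9 from the α face (the β face is screened by the adjacent axial C10 methyl), so the C9–O9 spiro bond forms in the radical-cation step with O α and C11 β; the tertiary radical 19 is oxidised at the anode (ECE sequence) and the cation is captured cis by the 7β-acetate carbonyl to give β-fused dioxolanylium 20, fixing O8 β and C17 α, and water opens 20 to the axial C8 acetate and equatorial C7 alcohol as cis-fused acyloxonium ions do; the closest known reactions are Moeller-type anodic olefin–alcohol cyclisations, acridinium-photoredox alkene hydroetherification through alkene radical cations, and acetoxonium neighbouring-group capture of the Woodward–Prévost type.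

Step 13
Reactants: 21 8β-acetoxy-7β-hydroxy spiro ether
Product: 23 diketone 8β-acetoxy-9α,13-epoxy-7-oxo-19,6β-olide carrying a spiro-cyclobutan-3-one at C13, via desilylated diol 22 (not isolated)
Conditions: CrO3, H2SO4, H2O–acetone (Jones reagent), 0 °C → rt
Reagents that add atoms: none
Why: Jones oxidation cleaves the secondary silyl ether to diol 22 and oxidises both secondary alcohols; the acidic medium and fast oxidation of the 7-hydroxyl forestall acetyl migration from O8 to O7, and C13 becomes prochiral.

Step 14
Reactants: 23 spiro-cyclobutanone diketone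
Product: 24 target (8β-acetoxy-9α,13R-epoxy-7-oxolabdane-19,6β:15,16-diolide)
Conditions: Sc(OTf)3 (10 mol %), pipecolic-acid-derived chiral N,N′-dioxide ligand (12 mol %, one enantiomer, selected for the 13R configuration), mCPBA (1.2 equiv), EtOAc, −20 °C
Reagents that add atoms: meta-chloroperbenzoic acid, OOC(=O)c1cccc(Cl)c1
Why: Catalytic asymmetric Baeyer–Villiger desymmetrisation of a prochiral 3,3-disubstituted cyclobutanone: the chiral scandium complex selects which diastereotopic methylene migrates, inserting oxygen on the methylene cis to C8 and fixing C13 as R (the antipodal ligand gives the 13-epimer); the strained cyclobutanone reacts far faster than the hindered α-acetoxy ketone at C7.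

## Compound list

1 | 2-methylphenol (o-cresol) | Cc1ccccc1O | starting material
2 | 2,6-dimethylphenol | Cc1cccc(C)c1O | intermediate
3 | 2,6-dimethyl-1,4-benzoquinone | CC1=CC(=O)C=C(C)C1=O | intermediate
4 | methyl (2E)-penta-2,4-dienoate | C=C/C=C/C(=O)OC | starting material
5 | endo cis-fused Diels–Alder adduct, methyl 4a,6-dimethyl-5,8-dioxo-1,4,4a,5,8,8a-hexahydronaphthalene-1-carboxylate (10β-Me, 5β-H, 4α-CO2Me, C2=C3, ring B C6(=O)–C7H=C8(Me)–C9(=O)) | CC1=CC(=O)[C@@H]2[C@H](C(=O)OC)C=CC[C@]2(C)C1=O | intermediate
6 | dilithium dienediolate of 5 (C4 and C5 planar; lithium ketene acetal at C19, lithium enolate at C6) | CC1=CC(O[Li])=C2C(=C(OC)O[Li])C=CC[C@]2(C)C1=O | intermediate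
7 | trans-fused keto ester, methyl 1,4a,6-trimethyl-5,8-dioxo-1,4,4a,5,8,8a-hexahydronaphthalene-1-carboxylate (4α-Me, 4β-CO2Me, 5α-H, 10β-Me) | CC1=CC(=O)[C@H]2[C@@](C)(C(=O)OC)C=CC[C@]2(C)C1=O | intermediate
8 | 6β-hydroxy ester from 7 (6β-OH, 9-oxo-Δ7, Δ2) | CC1=C[C@@H](O)[C@H]2[C@@](C)(C(=O)OC)C=CC[C@]2(C)C1=O | intermediate
9 | lactone enone: 19,6β-lactone of 6β-hydroxy-4α,8,10β-trimethyl-9-oxo-Δ2,Δ7-octalin-4β-carboxylic acid (5α-H) | CC1=C[C@H]2OC(=O)[C@@]3(C)C=CC[C@@](C)([C@@H]23)C1=O | intermediate
10 | 3-[(tert-butyldimethylsilyl)oxy]cyclobutan-1-one | O=C1CC(O[Si](C)(C)C(C)(C)C)C1 | starting material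
11 | cis-3-[(tert-butyldimethylsilyl)oxy]-1-ethynylcyclobutan-1-ol (OH cis to OSi) | C#C[C@]1(O)C[C@@H](O[Si](C)(C)C(C)(C)C)C1 | intermediate
12 | dilithio derivative of 11 (lithium alkynide, lithium alkoxide) | [Li]C#C[C@]1(O[Li])C[C@@H](O[Si](C)(C)C(C)(C)C)C1 | intermediate
13 | 9β-hydroxy-9α-alkynyl adduct of 9 (Δ2, Δ7; alkyne ends in the 1-hydroxy-3-silyloxycyclobutyl group) | CC1=C[C@H]2OC(=O)[C@@]3(C)C=CC[C@@](C)([C@@H]23)[C@]1(O)C#C[C@]4(O)C[C@@H](O[Si](C)(C)C(C)(C)C)C4 | intermediate
14 | enynone: 7-oxo-Δ8 lactone with C9–C≡C–cyclobutanol side chain, Δ2 | O=C1[C@H]2OC(=O)[C@@]3(C)C=CC[C@@](C)([C@@H]23)C(C#C[C@]4(O)C[C@@H](O[Si](C)(C)C(C)(C)C)C4)=C1C | intermediate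
15 | 7-oxo-Δ8 lactone with saturated ring A and C9–CH2CH2–cyclobutanol side chain | O=C1[C@H]2OC(=O)[C@@]3(C)CCC[C@@](C)([C@@H]23)C(CC[C@]4(O)C[C@@H](O[Si](C)(C)C(C)(C)C)C4)=C1C | intermediate
16 | 7β-hydroxy-Δ8 lactone (allylic alcohol) | O[C@H]1[C@H]2OC(=O)[C@@]3(C)CCC[C@@](C)([C@@H]23)C(CC[C@]4(O)C[C@@H](O[Si](C)(C)C(C)(C)C)C4)=C1C | intermediate
17 | 7β-acetoxy-Δ8 lactone (allylic acetate, free tertiary cyclobutanol) | CC(=O)O[C@H]1[C@H]2OC(=O)[C@@]3(C)CCC[C@@](C)([C@@H]23)C(CC[C@]4(O)C[C@@H](O[Si](C)(C)C(C)(C)C)C4)=C1C | intermediate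
18 | alkene radical cation of 17 (drawn with C9 cationic, C8 radical) | CC(=O)O[C@H]1[C@H]2OC(=O)[C@@]3(C)CCC[C@@](C)([C@@H]23)[C+](CC[C@]4(O)C[C@@H](O[Si](C)(C)C(C)(C)C)C4)[C]1C | intermediate
19 | tertiary C8 radical after 9α-O spiro-ether closure | CC(=O)O[C@H]1[C@H]2OC(=O)[C@@]3(C)CCC[C@@](C)([C@@H]23)[C@@]4(CC[C@]5(O4)C[C@@H](O[Si](C)(C)C(C)(C)C)C5)[C]1C | intermediate
20 | 7β,8β-fused 2-methyl-1,3-dioxolan-2-ylium cation (9α,13-spiro ether in place) | CC1=[O+][C@@]2(C)[C@@H](O1)[C@H]1OC(=O)[C@@]3(C)CCC[C@@](C)([C@@H]13)[C@@]24CC[C@]1(O4)C[C@@H](O[Si](C)(C)C(C)(C)C)C1 | intermediate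
21 | 8β-acetoxy-7β-hydroxy-8α-methyl-9α,13-epoxy-19,6β-olide, C13 spiro to 3-silyloxycyclobutane | CC(=O)O[C@@]1(C)[C@@H](O)[C@H]2OC(=O)[C@@]3(C)CCC[C@@](C)([C@@H]23)[C@@]12CC[C@]1(O2)C[C@@H](O[Si](C)(C)C(C)(C)C)C1 | intermediate
22 | desilylated diol of 21 (7β-OH and cyclobutanol OH) | CC(=O)O[C@@]1(C)[C@@H](O)[C@H]2OC(=O)[C@@]3(C)CCC[C@@](C)([C@@H]23)[C@@]12CC[C@]1(O2)C[C@@H](O)C1 | intermediate
23 | 8β-acetoxy-9α,13-epoxy-7-oxo-19,6β-olide, C13 spiro to cyclobutan-3-one (C13 prochiral) | CC(=O)O[C@@]1(C)C(=O)[C@H]2OC(=O)[C@@]3(C)CCC[C@@](C)([C@@H]23)[C@@]12CCC1(O2)CC(=O)C1 | intermediate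
24 | 8β-acetoxy-9α,13R-epoxy-7-oxolabdane-19,6β:15,16-diolide (CNP0259020.1) | CC(=O)O[C@@]1(C)C(=O)[C@H]2OC(=O)[C@@]3(C)CCC[C@@](C)([C@@H]23)[C@@]12CC[C@@]1(COC(=O)C1)O2 | target

## Step count and risks

Total step count: 14. Longest linear sequence: 13 steps (1 → 24 through steps 1–5 and 7–14); step 6 is a one-step side branch.

Three steps most likely to fail:

Step 12 (anodic radical-cation spiroetherification with acetoxonium relay). The radical cation may lose a proton or rearrange before the alcohol closes, or the acetate may not capture the C8 cation. The fallback sets out from 16 and comes back at 21. Directed epoxidation of 16 with VO(acac)2 and t-BuOOH, syn to the 7β-hydroxyl, gives the 8β,9β-epoxy-7β-ol F1. Catalytic camphorsulfonic acid then lets the tertiary cyclobutanol open the epoxide 5-exo at C9 with inversion, giving the 9α,13-spiro ether 7β,8β-diol F2. Trimethyl orthoacetate with catalytic acid converts the cis-diol into the cyclic orthoacetate F3, and aqueous acetic acid opens it to the axial ester, which is 21.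

Step 3 (enantioselective Diels–Alder with an electron-poor, Lewis-basic diene). The ester may sequester the chiral Lewis acid, and reactivity or ee may be low. The fallback sets out from 3 and 4 and comes back at 5. Stoichiometric achiral BF3·OEt2 (CH2Cl2, −20 °C) keeps the same regiochemistry through coordination at the unhindered C6 carbonyl and gives 5 as a racemate together with its mirror image ent-5 F4. Preparative chromatography on a chiral stationary phase (SFC) separates the two, and 5 continues into step 4.

Step 14 (catalyst-controlled Baeyer–Villiger desymmetrisation next to existing stereocentres). The substrate may override the catalyst and give low selectivity at C13. The fallback sets out from 23 and comes back at 24. Unselective oxidation with mCPBA and NaHCO3 gives 24 together with the 13-epimer of 24 F5, which are separated by chromatography. F5 is then equilibrated with catalytic DBU through the ring-opened 9α-hydroxy butenolide F6 (retro-oxa-Michael then oxa-Michael re-closure), and the recovered mixture is separated again to recycle material into 24.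

## Further compounds

F1 | step 12 | 8β,9β-epoxide of 16 (7β-OH retained, tertiary cyclobutanol free) | O1[C@@]2(C)[C@@H](O)[C@H]3OC(=O)[C@@]4(C)CCC[C@@](C)([C@@H]34)[C@@]12CC[C@]1(O)C[C@@H](O[Si](C)(C)C(C)(C)C)C1
F2 | step 12 | 7β,8β-dihydroxy-8α-methyl-9α,13-epoxy spiro ether (silyloxycyclobutane retained) | O[C@@]1(C)[C@@H](O)[C@H]2OC(=O)[C@@]3(C)CCC[C@@](C)([C@@H]23)[C@@]12CC[C@]1(O2)C[C@@H](O[Si](C)(C)C(C)(C)C)C1
F3 | step 12 | 7β,8β-O-(1-methoxyethylidene) cyclic orthoacetate of F2 | COC1(C)O[C@@]2(C)[C@@H](O1)[C@H]1OC(=O)[C@@]3(C)CCC[C@@](C)([C@@H]13)[C@@]24CC[C@]1(O4)C[C@@H](O[Si](C)(C)C(C)(C)C)C1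
F4 | step 3 | ent-5, mirror image of adduct 5 | CC1=CC(=O)[C@H]2[C@@H](C(=O)OC)C=CC[C@@]2(C)C1=O
F5 | step 14 | 13-epimer of 24 (13S) | CC(=O)O[C@@]1(C)C(=O)[C@H]2OC(=O)[C@@]3(C)CCC[C@@](C)([C@@H]23)[C@@]12CC[C@]1(COC(=O)C1)O2
F6 | step 14 | ring-opened 8β-acetoxy-9α-hydroxy-7-oxo-19,6β-olide with a 4-substituted furan-2(5H)-one (Δ13 butenolide) side chain | CC(=O)O[C@@]1(C)C(=O)[C@H]2OC(=O)[C@@]3(C)CCC[C@@](C)([C@@H]23)[C@@]1(O)CCC1=CC(=O)OC1
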